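**Retrosynthetic overview**

1. Target 26 ⇐ removal of three MOM groups ⇐ Claisen–Schmidt condensation (enone C=C) of acetylchromane 22 with aldehyde 24; the acetyl group enters at C6 of MOM ether 20 by directed ortho-lithiation between OMOM and OMe.
2. Chromane 19 ⇐ one-pot aryne relay on the open-chain aryl ether 14: aryne C4a≡C5, closure of the pyran ring through the benzylic C4–C4a bond by the tethered CH2Li, then oxidation of the resulting C5–Li to the C5–OH.
3. Enabling feature (chromane numbering O1, C2, C3, C4, C4a, C5 to C8, C8a): aromatic C4a lies between the two oxygen-bearing ring carbons C8a (pyran O1) and C5 (phenol OH). A triple bond C4a≡C5 can therefore take up C4 and the C5 oxygen on neighbouring atoms, and the three-atom tether O1–C2–C3 lets C4 reach only C4a.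
4. 14 ⇐ SNAr of tertiary alcohol 9 on 4-bromo-3,5-difluoroanisole 10 (one F is displaced to make O1–C8a; the other F and the Br later make the aryne); 9 ⇐ auxiliary-controlled prenylation that sets C3 (R).
5. Ring order: rings A and B are bought as benzenes; the pyran ring is the only ring formed (step 8).

Key step: step 8

Assumption: acid 1 is taken as a purchasable building block (otherwise it is the hydrolysed oxa-Michael adduct of 4-methoxybenzyl alcohol and an acrylate ester).

**Route**

Step 1
Reactants: 1 3-[(4-methoxybenzyl)oxy]propanoic acid; 2 (4R)-4-benzyl-1,3-oxazolidin-2-one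
Product: 4 (4R)-4-benzyl-3-{3-[(4-methoxybenzyl)oxy]propanoyl}-1,3-oxazolidin-2-one, via mixed pivalic anhydride 3 (not isolated)
Conditions: t-BuCOCl, Et3N, THF, −20 °C; then LiCl, 2, −20 °C → rt
Reagents that add atoms: none
Why: N-acylation of the oxazolidinone by the mixed pivalic anhydride with LiCl/Et3N activation is the standard mild route to N-acyl oxazolidinones and involves no stereocenter of the chain.

Step 2
Reactants: 4 (4R)-4-benzyl-3-{3-[(4-methoxybenzyl)oxy]propanoyl}-1,3-oxazolidin-2-one; 5 1-bromo-3-methylbut-2-ene (prenyl bromide)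
Product: 7 (4R)-4-benzyl-3-[(2R)-2-{[(4-methoxybenzyl)oxy]methyl}-5-methylhex-4-enoyl]-1,3-oxazolidin-2-one, via sodium Z-enolate 6 (not isolated)
Conditions: NaN(SiMe3)2, THF, −78 °C; then 5, −78 → −40 °C
Reagents that add atoms: none
Why: Evans asymmetric alkylation: NaN(SiMe3)2 should give the chelated Z-enolate, which the reactive allylic bromide attacks on the face opposite the benzyl group of the (4R)-auxiliary, setting the (R) configuration of the carbon that becomes C3.

Step 3
Reactants: 7 (4R)-4-benzyl-3-[(2R)-2-{[(4-methoxybenzyl)oxy]methyl}-5-methylhex-4-enoyl]-1,3-oxazolidin-2-one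
Product: 8 methyl (2R)-2-{[(4-methoxybenzyl)oxy]methyl}-5-methylhex-4-enoate
Conditions: MeMgBr (1.2 equiv), MeOH, 0 °C
Reagents that add atoms: methanol (CO)
Why: Transesterification with bromomagnesium methoxide attacks the exocyclic imide carbonyl under weakly basic conditions, which should release the auxiliary without epimerising the α-stereocenter or eliminating the β-alkoxy group.

Step 4
Reactants: 8 methyl (2R)-2-{[(4-methoxybenzyl)oxy]methyl}-5-methylhex-4-enoate
Product: 9 (3R)-3-{[(4-methoxybenzyl)oxy]methyl}-2,6-dimethylhept-5-en-2-ol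
Conditions: MeMgBr (3 equiv), THF, 0 °C → rt; aq NH4Cl
Reagents that add atoms: methylmagnesium bromide (C[Mg]Br)
Why: Double Grignard addition to the methyl ester gives the tertiary alcohol, and because addition to the ester and to the transient ketone is faster than enolisation the α-stereocenter should be retained.

Step 5
Reactants: 9 (3R)-3-{[(4-methoxybenzyl)oxy]methyl}-2,6-dimethylhept-5-en-2-ol; 10 2-bromo-1,3-difluoro-5-methoxybenzene (4-bromo-3,5-difluoroanisole)
Product: 12 2-bromo-1-fluoro-5-methoxy-3-{[(3R)-3-{[(4-methoxybenzyl)oxy]methyl}-2,6-dimethylhept-5-en-2-yl]oxy}benzene, via potassium alkoxide 11 (not isolated)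
Conditions: KN(SiMe3)2 (1.0 equiv), THF, 0 °C; then 10 (1.5 equiv), DMPU, 60 °C
Reagents that add atoms: none
Why: Nucleophilic aromatic substitution (addition–elimination): the potassium tertiary alkoxide should add at one of the two equivalent C–F carbons, activated by the ortho bromine and the meta fluorine, and expel fluoride, the best SNAr leaving group, while the C–Br bond and the second fluorine remain.

Step 6
Reactants: 12 2-bromo-1-fluoro-5-methoxy-3-{[(3R)-3-{[(4-methoxybenzyl)oxy]methyl}-2,6-dimethylhept-5-en-2-yl]oxy}benzene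
Product: 13 (2R)-2-[2-(2-bromo-3-fluoro-5-methoxyphenoxy)propan-2-yl]-5-methylhex-4-en-1-ol
Conditions: DDQ, CH2Cl2/pH 7 buffer, 0 °C → rt
Reagents that add atoms: none
Why: Oxidative PMB ether cleavage: DDQ abstracts hydride only from the electron-rich 4-methoxybenzyl position and water hydrolyses the oxocarbenium ion, so the alkene, the aryl halides and the tert-alkyl aryl ether should not be affected.

Step 7
Reactants: 13 (2R)-2-[2-(2-bromo-3-fluoro-5-methoxyphenoxy)propan-2-yl]-5-methylhex-4-en-1-ol
Product: 14 2-bromo-1-fluoro-3-{[(3S)-3-(iodomethyl)-2,6-dimethylhept-5-en-2-yl]oxy}-5-methoxybenzene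
Conditions: I2, PPh3, imidazole, toluene/MeCN, 0 → 50 °C
Reagents that add atoms: iodine (II)
Why: Appel-type iodination (PPh3/I2/imidazole) substitutes the activated primary oxygen by iodide in an SN2 step at CH2, which leaves the neighbouring stereocenter untouched (the descriptor changes to S only because CH2I now outranks the ether carbon).

Step 8
Reactants: 14 2-bromo-1-fluoro-3-{[(3S)-3-(iodomethyl)-2,6-dimethylhept-5-en-2-yl]oxy}-5-methoxybenzene
Product: 19 (3R)-7-methoxy-2,2-dimethyl-3-(3-methylbut-2-en-1-yl)-3,4-dihydro-2H-chromen-5-ol, via dilithio species 15 (not isolated), via tethered aryne 16 (not isolated), via 5-lithiochromane 17 (not isolated), via dimethyl arylboronate 18 (not isolated)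
Conditions: t-BuLi (4.1 equiv), pentane/Et2O, −78 °C; THF, −78 → 0 °C; B(OMe)3, −78 °C → rt; NaOH, H2O2, H2O, 0 °C → rt
Reagents that add atoms: hydrogen peroxide (OO)
Why: Lithium–iodine and lithium–bromine exchange with t-BuLi should give the dilithio species 15 (alkyllithium at C4, aryllithium at C4a), whose aryllithium loses LiF on warming to give the aryne 16 with the triple bond C4a≡C5. The tethered primary alkyllithium then adds across the aryne (intramolecular carbolithiation, 6-exo-dig closure of the pyran ring) to form the C4–C4a bond and the new aryllithium 17 at C5, which B(OMe)3 and alkaline H2O2 convert into the phenol. The closest known reaction type is the anionic cyclization of benzyne-tethered alkyl-, alkenyl- and benzyllithiums, including ether-tethered cases that close six-membered rings, followed by electrophilic trapping of the aryllithium formed. No new stereocenter is formed, and C3 carries neither an acidic hydrogen nor a leaving group, so it should pass unchanged. The selectivity needed is the side of the triple bond that takes the carbon: the three-atom tether from O1 on C8a can reach only C4a (attack at C5 would need a meta bridge), the bromine fixes the lithium at C4a, and the fluorine on C5 is the only leaving group beside it, so a single aryne and a single ring closure are expected. The prenyl alkene is not attacked by the organolithiums at these temperatures, and high dilution should suppress intermolecular capture of the aryne.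

Step 9
Reactants: 19 (3R)-7-methoxy-2,2-dimethyl-3-(3-methylbut-2-en-1-yl)-3,4-dihydro-2H-chromen-5-ol
Product: 20 (3R)-7-methoxy-5-(methoxymethoxy)-2,2-dimethyl-3-(3-methylbut-2-en-1-yl)-3,4-dihydro-2H-chromene
Conditions: MOMCl, i-Pr2NEt, CH2Cl2, 0 °C → rt
Reagents that add atoms: chloromethyl methyl ether (COCCl)
Why: Williamson-type O-alkylation of the phenol with the reactive chloromethyl ether gives the MOM ether, which protects the phenol against the later bases and serves as the directing group of the next step.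

Step 10
Reactants: 20 (3R)-7-methoxy-5-(methoxymethoxy)-2,2-dimethyl-3-(3-methylbut-2-en-1-yl)-3,4-dihydro-2H-chromene
Product: 22 1-[(3R)-7-methoxy-5-(methoxymethoxy)-2,2-dimethyl-3-(3-methylbut-2-en-1-yl)-3,4-dihydro-2H-chromen-6-yl]ethan-1-one, via 6-lithio derivative 21 (not isolated)
Conditions: n-BuLi, TMEDA, THF, −78 → 0 °C; then MeC(O)N(OMe)Me, −78 °C → rt
Reagents that add atoms: N-methoxy-N-methylacetamide (CC(=O)N(C)OC)
Why: Directed ortho-metalation: C6–H lies between the chelating OMOM group and the OMe group and should be removed preferentially by n-BuLi/TMEDA, and acylation of the aryllithium with the Weinreb amide stops at the ketone because the tetrahedral chelate is stable until work-up.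

Step 11
Reactants: 23 2,4-dihydroxybenzaldehyde
Product: 24 2,4-bis(methoxymethoxy)benzaldehyde
Conditions: NaH, DMF, 0 °C; MOMCl, 0 °C → rt
Reagents that add atoms: chloromethyl methyl ether (COCCl)
Why: Williamson-type O-alkylation of the bis-phenoxide with MOMCl in DMF, where NaH also deprotonates the hydrogen-bonded ortho hydroxyl so that both phenols are protected.

Step 12
Reactants: 22 1-[(3R)-7-methoxy-5-(methoxymethoxy)-2,2-dimethyl-3-(3-methylbut-2-en-1-yl)-3,4-dihydro-2H-chromen-6-yl]ethan-1-one; 24 2,4-bis(methoxymethoxy)benzaldehyde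
Product: 25 (2E)-3-[2,4-bis(methoxymethoxy)phenyl]-1-[(3R)-7-methoxy-5-(methoxymethoxy)-2,2-dimethyl-3-(3-methylbut-2-en-1-yl)-3,4-dihydro-2H-chromen-6-yl]prop-2-en-1-one
Conditions: KOH, EtOH/H2O, rt
Reagents that add atoms: none
Why: Claisen–Schmidt condensation (crossed aldol with E1cB dehydration) of the methyl ketone enolate with the non-enolisable aldehyde should give the conjugated enone with the thermodynamically favoured E geometry, and the MOM ethers are stable to hydroxide.

Step 13
Reactants: 25 (2E)-3-[2,4-bis(methoxymethoxy)phenyl]-1-[(3R)-7-methoxy-5-(methoxymethoxy)-2,2-dimethyl-3-(3-methylbut-2-en-1-yl)-3,4-dihydro-2H-chromen-6-yl]prop-2-en-1-one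
Product: 26 (2E)-3-(2,4-dihydroxyphenyl)-1-[(3R)-5-hydroxy-7-methoxy-2,2-dimethyl-3-(3-methylbut-2-en-1-yl)-3,4-dihydro-2H-chromen-6-yl]prop-2-en-1-one (CNP0333857.1)
Conditions: 3 M HCl, MeOH, rt → 40 °C
Reagents that add atoms: none
Why: Acid-catalysed acetal cleavage removes the three MOM groups, the one ortho to the ketone fastest, and dilute HCl in methanol near room temperature is chosen so that the prenyl alkene, the chromane ether and the hydroxychalcone should survive.

**Compound list**

1 | 3-[(4-methoxybenzyl)oxy]propanoic acid | COc1ccc(COCCC(=O)O)cc1 | starting material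
2 | (4R)-4-benzyl-1,3-oxazolidin-2-one | O=C1OC[C@@H](Cc2ccccc2)N1 | starting material
3 | 3-[(4-methoxybenzyl)oxy]propanoic pivalic anhydride | COc1ccc(COCCC(=O)OC(=O)C(C)(C)C)cc1 | intermediate
4 | (4R)-4-benzyl-3-{3-[(4-methoxybenzyl)oxy]propanoyl}-1,3-oxazolidin-2-one | COc1ccc(COCCC(=O)N2[C@H](Cc3ccccc3)COC2=O)cc1 | intermediate
5 | 1-bromo-3-methylbut-2-ene (prenyl bromide) | CC(C)=CCBr | starting material
6 | sodium Z-enolate of 4 | COc1ccc(COC/C=C(\[O-])N2[C@H](Cc3ccccc3)COC2=O)cc1.[Na+] | intermediate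
7 | (4R)-4-benzyl-3-[(2R)-2-{[(4-methoxybenzyl)oxy]methyl}-5-methylhex-4-enoyl]-1,3-oxazolidin-2-one | COc1ccc(COC[C@@H](CC=C(C)C)C(=O)N2[C@H](Cc3ccccc3)COC2=O)cc1 | intermediate
8 | methyl (2R)-2-{[(4-methoxybenzyl)oxy]methyl}-5-methylhex-4-enoate | COc1ccc(COC[C@@H](CC=C(C)C)C(=O)OC)cc1 | intermediate
9 | (3R)-3-{[(4-methoxybenzyl)oxy]methyl}-2,6-dimethylhept-5-en-2-ol | COc1ccc(COC[C@@H](CC=C(C)C)C(C)(C)O)cc1 | intermediate
10 | 2-bromo-1,3-difluoro-5-methoxybenzene (4-bromo-3,5-difluoroanisole) | COc1cc(F)c(Br)c(F)c1 | starting material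
11 | potassium alkoxide of 9 | COc1ccc(COC[C@@H](CC=C(C)C)C(C)(C)[O-])cc1.[K+] | intermediate
12 | 2-bromo-1-fluoro-5-methoxy-3-{[(3R)-3-{[(4-methoxybenzyl)oxy]methyl}-2,6-dimethylhept-5-en-2-yl]oxy}benzene | COc1ccc(COC[C@@H](CC=C(C)C)C(C)(C)Oc2cc(OC)cc(F)c2Br)cc1 | intermediate
13 | (2R)-2-[2-(2-bromo-3-fluoro-5-methoxyphenoxy)propan-2-yl]-5-methylhex-4-en-1-ol | OC[C@@H](CC=C(C)C)C(C)(C)Oc1cc(OC)cc(F)c1Br | intermediate
14 | 2-bromo-1-fluoro-3-{[(3S)-3-(iodomethyl)-2,6-dimethylhept-5-en-2-yl]oxy}-5-methoxybenzene | IC[C@@H](CC=C(C)C)C(C)(C)Oc1cc(OC)cc(F)c1Br | intermediate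
15 | dilithio species from 14 (alkyllithium at C4, aryllithium at C4a) | [Li]C[C@@H](CC=C(C)C)C(C)(C)Oc1cc(OC)cc(F)c1[Li] | intermediate
16 | aryne (C4a≡C5) with tethered alkyllithium | [Li]C[C@@H](CC=C(C)C)C(C)(C)OC1=CC(OC)=CC#C1 | intermediate
17 | (3R)-5-lithio-7-methoxy-2,2-dimethyl-3-(3-methylbut-2-en-1-yl)-3,4-dihydro-2H-chromene | COc1cc([Li])c2C[C@@H](CC=C(C)C)C(C)(C)Oc2c1 | intermediate
18 | dimethyl [(3R)-7-methoxy-2,2-dimethyl-3-(3-methylbut-2-en-1-yl)-3,4-dihydro-2H-chromen-5-yl]boronate | COc1cc(B(OC)OC)c2C[C@@H](CC=C(C)C)C(C)(C)Oc2c1 | intermediate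
19 | (3R)-7-methoxy-2,2-dimethyl-3-(3-methylbut-2-en-1-yl)-3,4-dihydro-2H-chromen-5-ol | COc1cc(O)c2C[C@@H](CC=C(C)C)C(C)(C)Oc2c1 | intermediate
20 | (3R)-7-methoxy-5-(methoxymethoxy)-2,2-dimethyl-3-(3-methylbut-2-en-1-yl)-3,4-dihydro-2H-chromene | COc1cc(OCOC)c2C[C@@H](CC=C(C)C)C(C)(C)Oc2c1 | intermediate
21 | 6-lithio derivative of 20 | COc1c([Li])c(OCOC)c2C[C@@H](CC=C(C)C)C(C)(C)Oc2c1 | intermediate
22 | 1-[(3R)-7-methoxy-5-(methoxymethoxy)-2,2-dimethyl-3-(3-methylbut-2-en-1-yl)-3,4-dihydro-2H-chromen-6-yl]ethan-1-one | COc1c(C(C)=O)c(OCOC)c2C[C@@H](CC=C(C)C)C(C)(C)Oc2c1 | intermediate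
23 | 2,4-dihydroxybenzaldehyde | O=Cc1ccc(O)cc1O | starting material
24 | 2,4-bis(methoxymethoxy)benzaldehyde | COCOc1ccc(C=O)c(OCOC)c1 | intermediate
25 | (2E)-3-[2,4-bis(methoxymethoxy)phenyl]-1-[(3R)-7-methoxy-5-(methoxymethoxy)-2,2-dimethyl-3-(3-methylbut-2-en-1-yl)-3,4-dihydro-2H-chromen-6-yl]prop-2-en-1-one | COc1c(C(=O)/C=C/c3ccc(OCOC)cc3OCOC)c(OCOC)c2C[C@@H](CC=C(C)C)C(C)(C)Oc2c1 | intermediate
26 | (2E)-3-(2,4-dihydroxyphenyl)-1-[(3R)-5-hydroxy-7-methoxy-2,2-dimethyl-3-(3-methylbut-2-en-1-yl)-3,4-dihydro-2H-chromen-6-yl]prop-2-en-1-one | COc1cc2c(c(O)c1C(=O)/C=C/c1ccc(O)cc1O)C[C@@H](CC=C(C)C)C(C)(C)O2 | target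

**Step count and risks**

Total step count: 13. Longest linear sequence: 12 steps (steps 1 to 10, 12 and 13); step 11 is the side branch.

Steps most likely to fail, with fallbacks:

Step 8 (aryne ring closure). The risk is capture of the aryne by something other than the tethered alkyllithium (residual t-BuLi, halide, a second molecule), or protonation of an organolithium before ring closure or before borylation. The fallback sets out from 12 and comes back at 19; it installs the C5 oxygen first and closes the same C4–C4a bond without an aryne. The remaining fluorine of 12 is displaced by NaOCH2CH2SiMe3 (DMF, 90 °C, SNAr) to give the silylethyl aryl ether F1. DDQ then frees the primary alcohol F2, and CBr4/PPh3 gives the primary bromide F3. A Parham cyclization (t-BuLi, THF, −100 °C → rt: bromine–lithium exchange at the aryl bromide, then intramolecular SN2 at CH2Br) gives the protected chromane F4. Bu4NF in DMF at 80 °C removes the silylethyl group to give phenol 19.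

Step 5 (SNAr etherification). The risk is slow addition of the hindered tertiary alkoxide to the only moderately activated fluoroarene, so that base-induced degradation of the alkoxide or of 10 competes. The fallback sets out from 9 and 10 and comes back at 12; it reverses the polarity of the ether synthesis. Hydroxide SNAr on 10 (KOH, DMSO/H2O, 100 °C) gives the phenol F5. Alcohol 9 is converted (n-BuLi, then Ph2PCl, THF) into the diphenylphosphinite F6. The oxidation–reduction condensation of F6 with F5 and 2,6-dimethyl-1,4-benzoquinone (CH2Cl2, rt), a phosphonium-mediated etherification known for tertiary alcohols, then gives 12.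

Step 10 (ortho-lithiation and acetylation). The risk is poor site selectivity of the lithiation (C8, between OMe and the ring oxygen, instead of C6) or allylic deprotonation of the prenyl group. The fallback sets out from 19 and comes back at 22. Magnesium-phenoxide ortho-formylation of 19 (MgCl2, Et3N, paraformaldehyde, MeCN, reflux) can only reach C6, because the other ortho position C4a is substituted, and gives the salicylaldehyde F7. MeMgBr gives the carbinol F8, MnO2 (CH2Cl2) oxidises it to the hydroxyacetophenone F9, and NaH/MOMCl in DMF gives 22.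

Further compounds
F1 | step 8 | {2-[2-bromo-5-methoxy-3-({(3R)-3-{[(4-methoxybenzyl)oxy]methyl}-2,6-dimethylhept-5-en-2-yl}oxy)phenoxy]ethyl}(trimethyl)silane | COc1ccc(COC[C@@H](CC=C(C)C)C(C)(C)Oc2cc(OC)cc(OCC[Si](C)(C)C)c2Br)cc1
F2 | step 8 | (2R)-2-(2-{2-bromo-5-methoxy-3-[2-(trimethylsilyl)ethoxy]phenoxy}propan-2-yl)-5-methylhex-4-en-1-ol | OC[C@@H](CC=C(C)C)C(C)(C)Oc1cc(OC)cc(OCC[Si](C)(C)C)c1Br
F3 | step 8 | [2-(2-bromo-3-{[(3S)-3-(bromomethyl)-2,6-dimethylhept-5-en-2-yl]oxy}-5-methoxyphenoxy)ethyl](trimethyl)silane | BrC[C@@H](CC=C(C)C)C(C)(C)Oc1cc(OC)cc(OCC[Si](C)(C)C)c1Br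
F4 | step 8 | (2-{[(3R)-7-methoxy-2,2-dimethyl-3-(3-methylbut-2-en-1-yl)-3,4-dihydro-2H-chromen-5-yl]oxy}ethyl)(trimethyl)silane | COc1cc(OCC[Si](C)(C)C)c2C[C@@H](CC=C(C)C)C(C)(C)Oc2c1
F5 | step 5 | 2-bromo-3-fluoro-5-methoxyphenol | COc1cc(O)c(Br)c(F)c1
F6 | step 5 | (3R)-3-{[(4-methoxybenzyl)oxy]methyl}-2,6-dimethylhept-5-en-2-yl diphenylphosphinite | COc1ccc(COC[C@@H](CC=C(C)C)C(C)(C)OP(c2ccccc2)c2ccccc2)cc1
F7 | step 10 | (3R)-5-hydroxy-7-methoxy-2,2-dimethyl-3-(3-methylbut-2-en-1-yl)-3,4-dihydro-2H-chromene-6-carbaldehyde | COc1c(C=O)c(O)c2C[C@@H](CC=C(C)C)C(C)(C)Oc2c1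
F8 | step 10 | (3R)-6-(1-hydroxyethyl)-7-methoxy-2,2-dimethyl-3-(3-methylbut-2-en-1-yl)-3,4-dihydro-2H-chromen-5-ol (both carbinol epimers) | COc1c(C(C)O)c(O)c2C[C@@H](CC=C(C)C)C(C)(C)Oc2c1
F9 | step 10 | 1-[(3R)-5-hydroxy-7-methoxy-2,2-dimethyl-3-(3-methylbut-2-en-1-yl)-3,4-dihydro-2H-chromen-6-yl]ethan-1-one | COc1c(C(C)=O)c(O)c2C[C@@H](CC=C(C)C)C(C)(C)Oc2c1
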